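**Strategy.** The decalin is cut across ring B: the cyclohexenone bonds C5–C10 and C8–C9 are made together by an intramolecular Diels–Alder reaction, the C6 carbonyl being carried as a silyl enol ether, the C7=C8 alkene arising later from it, and the four carbons C1–C4 serving as tether and becoming ring A. One thermal operation thus closes both rings and sets quaternary C10, C9 and the ring fusion from a single stereocentre, C3. The precursor is an acyclic triene in which a (Z)-β-methyl enoate (C9=C10) is joined by the chain C1–C4, carrying the C3 benzyl carbonate and the C4 gem-dimethyl group, to a C5–C8 diene silyloxylated at C6. C3 is inverted afterwards; isofraxidin and the isovalerate follow.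

Key step: step 11

Remark: the target is read as 3α-acyloxy, 5α-H, 9β-H (C11 on the α face, trans to the C10 methyl) and 10β-methyl; ring compounds are named on the drimane skeleton (4,4,8,10-tetramethyldecalin with C11 on C9), β meaning the face of the C10 methyl.

**Route**

Step 1
Reactants: 1 3-methylcyclohex-2-en-1-one
Product: 2 trimethyl[(5-methylcyclohexa-1,5-dien-1-yl)oxy]silane
Conditions: LiN(i-Pr)2, THF, −78 °C; then Me3SiCl, −78 °C → rt
Reagents that add atoms: chlorotrimethylsilane, C[Si](C)(C)Cl
Why: Kinetic α′-deprotonation of the enone at C6 followed by O-silylation (enolate trapping) should give the cross-conjugated 2-silyloxydiene; no stereocentre is formed.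

Step 2
Reactants: 2 trimethyl[(5-methylcyclohexa-1,5-dien-1-yl)oxy]silane
Product: 4 6-hydroxy-3-methylcyclohex-2-en-1-one (racemic), via α-silyloxy ketone 3 (not isolated)
Conditions: mCPBA, hexane, −15 °C → rt; then 1 M aq. HCl, THF, 0 °C
Reagents that add atoms: 3-chloroperoxybenzoic acid, OOC(=O)c1cccc(Cl)c1
Why: In this Rubottom oxidation the peracid epoxidises the electron-rich enol ether alkene, silyl migration opens the epoxide to 3 and dilute acid removes the silyl group; the carbinol centre forms as a racemate, which does not matter because it becomes the aldehyde carbon in step 3.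

Step 3
Reactants: 4 6-hydroxy-3-methylcyclohex-2-en-1-one
Product: 5 methyl (2Z)-3-methyl-6-oxohex-2-enoate
Conditions: Pb(OAc)4, MeOH/toluene 1:1, 0 °C → rt
Reagents that add atoms: methanol, CO
Why: Oxidative α-ketol cleavage (Criegee-type fission of the methanol hemiketal) breaks the ring bond between the carbonyl and carbinol carbons to a methyl ester and an aldehyde, and because the trisubstituted alkene was part of the six-membered ring the chain and the ester must emerge cis, i.e. as the Z-enoate; no stereocentre is formed.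

Step 4
Reactants: 5 methyl (2Z)-3-methyl-6-oxohex-2-enoate; 6 3-methylbuta-1,2-diene
Product: 8 methyl (2Z,6S)-6-hydroxy-3,7,7-trimethylnona-2,8-dienoate, via diisopinocampheylborinate 7 (not isolated)
Conditions: (+)-Ipc2BH [from (−)-α-pinene], THF, −25 °C; then 5, Et2O, −78 °C; then NaBO3·4H2O, THF/H2O, rt
Reagents that add atoms: (+)-diisopinocampheylborane (its boron and both isopinocampheyl groups are kept only in 7), B([C@H]1C[C@H]2C[C@@H]([C@@H]1C)C2(C)C)[C@H]1C[C@H]2C[C@@H]([C@@H]1C)C2(C)C
Why: Hydroboration of the allene gives the B-prenyl borane, which adds to the aldehyde through a chair-like six-membered transition state with allyl transposition (Brown asymmetric prenylation), forming the C3–C4 bond, the gem-dimethyl carbon C4 and the C5=C6 vinyl group, the isopinocampheyl groups from (−)-α-pinene directing attack to the Re face so that C3 is S; this step fixes the optical purity of the route, and perborate then cleaves 7.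

Step 5
Reactants: 8 methyl (2Z,6S)-6-hydroxy-3,7,7-trimethylnona-2,8-dienoate
Product: 9 methyl (2Z,6S)-6-{[(benzyloxy)carbonyl]oxy}-3,7,7-trimethylnona-2,8-dienoate
Conditions: CbzCl, DMAP, CH2Cl2, 0 °C → rt
Reagents that add atoms: benzyl chloroformate, O=C(Cl)OCc1ccccc1
Why: DMAP-mediated acylation with the chloroformate should convert the hindered secondary alcohol into a benzyl carbonate, chosen because it survives hydroboration, divalent chromium and silyl triflate and can later be removed by hydrogenolysis without touching a silyl enol ether; C3 is untouched.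

Step 6
Reactants: 9 methyl (2Z,6S)-6-{[(benzyloxy)carbonyl]oxy}-3,7,7-trimethylnona-2,8-dienoate
Product: 11 methyl (2Z,6S)-6-{[(benzyloxy)carbonyl]oxy}-9-hydroxy-3,7,7-trimethylnon-2-enoate, via B-alkyl-9-BBN adduct 10 (not isolated)
Conditions: 9-BBN, THF, 0 °C → rt; then 30% H2O2, aq. NaOAc, 0 °C → rt
Reagents that add atoms: 9-borabicyclo[3.3.1]nonane (kept only in 10), B1C2CCCC1CCC2; hydrogen peroxide, OO
Why: Anti-Markovnikov hydroboration–oxidation with the bulky borane takes place only at the monosubstituted C5=C6 alkene (the conjugated trisubstituted enoate is inert), boron going to terminal C6, and acetate-buffered peroxide oxidises 10 without hydrolysing carbonate or ester; no stereocentre is formed.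

Step 7
Reactants: 11 methyl (2Z,6S)-6-{[(benzyloxy)carbonyl]oxy}-9-hydroxy-3,7,7-trimethylnon-2-enoate
Product: 12 methyl (2Z,6S)-6-{[(benzyloxy)carbonyl]oxy}-3,7,7-trimethyl-9-oxonon-2-enoate
Conditions: Dess–Martin periodinane, CH2Cl2, rt
Reagents that add atoms: none
Why: Dess–Martin oxidation of the primary alcohol to the aldehyde under neutral conditions leaves the Z-enoate, the carbonate and C3 untouched.

Step 8
Reactants: 12 methyl (2Z,6S)-6-{[(benzyloxy)carbonyl]oxy}-3,7,7-trimethyl-9-oxonon-2-enoate; 13 (E)-1-bromoprop-1-ene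
Product: 14 methyl (2Z,6S,10E)-6-{[(benzyloxy)carbonyl]oxy}-9-hydroxy-3,7,7-trimethyldodeca-2,10-dienoate (both C9 epimers)
Conditions: CrCl2, NiCl2 (cat.), DMF, rt
Reagents that add atoms: none
Why: In this Nozaki–Hiyama–Kishi coupling the alkenylchromium species formed from 13 under nickel catalysis adds only to the aldehyde in the presence of ester and carbonate and keeps the E geometry; the new carbinol centre forms as a mixture that the next oxidation removes.

Step 9
Reactants: 14 methyl (2Z,6S,10E)-6-{[(benzyloxy)carbonyl]oxy}-9-hydroxy-3,7,7-trimethyldodeca-2,10-dienoate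
Product: 15 methyl (2Z,6S,10E)-6-{[(benzyloxy)carbonyl]oxy}-3,7,7-trimethyl-9-oxododeca-2,10-dienoate
Conditions: Dess–Martin periodinane, CH2Cl2, rt
Reagents that add atoms: none
Why: Dess–Martin oxidation of the allylic alcohol gives the (E)-propenyl ketone and erases the carbinol centre made in step 8.

Step 10
Reactants: 15 methyl (2Z,6S,10E)-6-{[(benzyloxy)carbonyl]oxy}-3,7,7-trimethyl-9-oxododeca-2,10-dienoate
Product: 16 methyl (2Z,6S,8Z,10E)-6-{[(benzyloxy)carbonyl]oxy}-9-[(tert-butyldimethylsilyl)oxy]-3,7,7-trimethyldodeca-2,8,10-trienoate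
Conditions: TBSOTf, Et3N, CH2Cl2, −78 → 0 °C
Reagents that add atoms: tert-butyldimethylsilyl trifluoromethanesulfonate, CC(C)(C)[Si](C)(C)OS(=O)(=O)C(F)(F)F
Why: Soft enolisation (silyl triflate activation of the ketone, amine deprotonation) on the α′ side at C5 should give the cross-conjugated 2-silyloxydiene, the Z enol ether (C4 cis to oxygen) being favoured because the quaternary C4 avoids allylic strain with the propenyl group, which puts the tether on the outside of the diene as the cycloaddition requires.

Step 11
Reactants: 16 methyl (2Z,6S,8Z,10E)-6-{[(benzyloxy)carbonyl]oxy}-9-[(tert-butyldimethylsilyl)oxy]-3,7,7-trimethyldodeca-2,8,10-trienoate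
Product: 17 methyl 3β-(benzyloxycarbonyloxy)-6-(tert-butyldimethylsilyloxy)drim-6-en-11-oate (5α-H; 8β-CH3; 9β-H; 10β-CH3)
Conditions: toluene (0.01 M), BHT (cat.), 180 °C, sealed base-washed tube
Reagents that add atoms: none
Why: Heating should bring about a concerted, asynchronous, suprafacial [4+2] cycloaddition between the electron-rich 2-silyloxydiene (C5=C6–C7=C8) and the Z-enoate (C9=C10), the nucleophilic diene terminus C5 bonding to the ester β-carbon C10 and C8 to C9; the closest known reaction type is the thermal type-1 intramolecular Diels–Alder reaction of 1,7,9-decatrienes carrying a 2-silyloxydiene, which gives decalone enol silanes. Ring B closes as the six-membered cycloaddition ring that holds both new bonds, and ring A closes as the six-membered carbocycle spanned by the tether C1–C4 with the tether-bearing end of the dienophile exo to the diene (C10 methyl endo, ester exo), which fuses the rings trans (5α-H). C9 is set against C10 by the Z geometry of the enoate (suprafacial addition puts the C10 methyl trans to the C11 ester), and C8 against C5 by the E,Z geometry of the diene, whose tether and C8 methyl both sit on outside positions. The absolute sense at C5, C9 and C10 is relayed from C3: in the chair-like folding of the tether the benzyl carbonate prefers the equatorial site, so the enoate offers one π-face to the diene. The step therefore needs π-facial selectivity of the dienophile relative to C3 together with trans ring fusion; the equatorial preference of the C3 substituent next to the gem-dimethyl carbon and the exo placement of the tether should secure them, and because C3 is still stereogenic a wrong-face adduct is a separable diastereomer, not the enantiomer.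

Step 12
Reactants: 17 methyl 3β-(benzyloxycarbonyloxy)-6-(tert-butyldimethylsilyloxy)drim-6-en-11-oate
Product: 18 methyl 6-(tert-butyldimethylsilyloxy)-3β-hydroxydrim-6-en-11-oate (5α-H; 8β-CH3; 9β-H; 10β-CH3)
Conditions: H2 (1 atm), Pd/C (palladium on carbon), EtOAc, rt
Reagents that add atoms: none
Why: Hydrogenolysis of the benzylic C–O bond followed by loss of CO2 from the carbonic acid monoester frees the 3β-alcohol under neutral conditions, the hindered trisubstituted silyl enol ether being hydrogenated far more slowly, so that C6 stays masked; no stereocentre changes.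

Step 13
Reactants: 18 methyl 6-(tert-butyldimethylsilyloxy)-3β-hydroxydrim-6-en-11-oate
Product: 19 methyl 6-(tert-butyldimethylsilyloxy)-3-oxodrim-6-en-11-oate (5α-H; 8β-CH3; 9β-H; 10β-CH3)
Conditions: Pr4N[RuO4] (TPAP, cat.), N-methylmorpholine N-oxide, 4 Å molecular sieves, CH2Cl2, rt
Reagents that add atoms: none
Why: Ley–Griffith oxidation converts the secondary alcohol into the C3 ketone under neutral conditions that a silyl enol ether tolerates; it removes the C3 centre once it has done its work, so any diastereomeric cycloadduct must be separated before this step.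

Step 14
Reactants: 19 methyl 6-(tert-butyldimethylsilyloxy)-3-oxodrim-6-en-11-oate
Product: 21 6-(tert-butyldimethylsilyloxy)drim-6-ene-3α,11-diol (5α-H; 8β-CH3; 9β-H; 10β-CH3), via 3α-hydroxy ester 20 (not isolated)
Conditions: Li[HB(s-Bu)3] (L-selectride), THF, −78 °C; then LiAlH4, −78 → 0 °C; aq. KNaC4H4O6 work-up
Reagents that add atoms: none
Why: The bulky trialkylborohydride attacks the C3 ketone along the equatorial trajectory (axial approach is blocked by the axial hydrogens on C1 and C5), giving the axial 3α-alcohol 20 without touching the ester at −78 °C, and LiAlH4 then reduces the hindered C11 ester to the primary alcohol (selectride ketone reduction followed by hydride ester reduction), the silyl enol ether shielding C6 from both hydrides.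

Step 15
Reactants: 21 6-(tert-butyldimethylsilyloxy)drim-6-ene-3α,11-diol; 22 isofraxidin (7-hydroxy-6,8-dimethoxy-2H-chromen-2-one)
Product: 23 7-{[6-(tert-butyldimethylsilyloxy)-3α-hydroxydrim-6-en-11-yl]oxy}-6,8-dimethoxy-2H-chromen-2-one (5α-H; 8β-CH3; 9β-H; 10β-CH3)
Conditions: PPh3, DIAD, THF, 0 °C → 40 °C
Reagents that add atoms: none
Why: In this Mitsunobu etherification the primary C11 alcohol is activated as its alkoxyphosphonium salt and displaced by the acidic phenol of 22, the axial 3α-alcohol next to the gem-dimethyl carbon being too hindered to react; no stereocentre is involved, and with C6 still masked there is no vinylogous β-elimination of the aryloxide.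

Step 16
Reactants: 23 7-{[6-(tert-butyldimethylsilyloxy)-3α-hydroxydrim-6-en-11-yl]oxy}-6,8-dimethoxy-2H-chromen-2-one; 24 isovaleryl chloride (3-methylbutanoyl chloride)
Product: 25 11-[(6,8-dimethoxy-2-oxo-2H-chromen-7-yl)oxy]-6-(tert-butyldimethylsilyloxy)drim-6-en-3α-yl 3-methylbutanoate (5α-H; 8β-CH3; 9β-H; 10β-CH3)
Conditions: pyridine, DMAP (cat.), CH2Cl2, 0 → 40 °C
Reagents that add atoms: none
Why: Nucleophile-catalysed (DMAP) acylation of the remaining axial 3α-alcohol with the acid chloride installs the isovalerate with retention at C3.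

Step 17
Reactants: 25 11-[(6,8-dimethoxy-2-oxo-2H-chromen-7-yl)oxy]-6-(tert-butyldimethylsilyloxy)drim-6-en-3α-yl 3-methylbutanoate
Product: 26 11-[(6,8-dimethoxy-2-oxo-2H-chromen-7-yl)oxy]-6-oxodrim-7-en-3α-yl 3-methylbutanoate (5α-H; 9β-H; 10β-CH3), the target CNP0279705.1
Conditions: Pd(OAc)2 (1.2 equiv), MeCN, rt → 40 °C
Reagents that add atoms: none
Why: In this Saegusa–Ito oxidation silicon-to-palladium exchange gives the C7-bound palladium enolate, whose only β-hydrogen is on C8, so syn β-hydride elimination gives the C7=C8 enone under neutral conditions, removing the C8 centre and leaving C5 and the base-sensitive C9 centre untouched.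

**Compound list**

1 | 3-methylcyclohex-2-en-1-one | CC1=CC(=O)CCC1 | starting material
2 | trimethyl[(5-methylcyclohexa-1,5-dien-1-yl)oxy]silane | CC1=CC(O[Si](C)(C)C)=CCC1 | intermediate
3 | 3-methyl-6-(trimethylsilyloxy)cyclohex-2-en-1-one (racemic) | CC1=CC(=O)C(O[Si](C)(C)C)CC1 | intermediate (not isolated)
4 | 6-hydroxy-3-methylcyclohex-2-en-1-one (racemic) | CC1=CC(=O)C(O)CC1 | intermediate
5 | methyl (2Z)-3-methyl-6-oxohex-2-enoate | O=CCC/C(C)=C\C(=O)OC | intermediate
6 | 3-methylbuta-1,2-diene | CC(C)=C=C | starting material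
7 | methyl (2Z,6S)-6-[(diisopinocampheylboryl)oxy]-3,7,7-trimethylnona-2,8-dienoate | C=CC(C)(C)[C@@H](OB([C@H]1C[C@H]2C[C@@H]([C@@H]1C)C2(C)C)[C@H]1C[C@H]2C[C@@H]([C@@H]1C)C2(C)C)CC/C(C)=C\C(=O)OC | intermediate (not isolated)
8 | methyl (2Z,6S)-6-hydroxy-3,7,7-trimethylnona-2,8-dienoate | C=CC(C)(C)[C@@H](O)CC/C(C)=C\C(=O)OC | intermediate
9 | methyl (2Z,6S)-6-{[(benzyloxy)carbonyl]oxy}-3,7,7-trimethylnona-2,8-dienoate | C=CC(C)(C)[C@@H](OC(=O)OCc1ccccc1)CC/C(C)=C\C(=O)OC | intermediate
10 | B-alkyl-9-BBN adduct of 9 (boron on C9 of the nonenoate chain) | C1CC2CCCC(C1)B2CCC(C)(C)[C@@H](OC(=O)OCc1ccccc1)CC/C(C)=C\C(=O)OC | intermediate (not isolated)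
11 | methyl (2Z,6S)-6-{[(benzyloxy)carbonyl]oxy}-9-hydroxy-3,7,7-trimethylnon-2-enoate | OCCC(C)(C)[C@@H](OC(=O)OCc1ccccc1)CC/C(C)=C\C(=O)OC | intermediate
12 | methyl (2Z,6S)-6-{[(benzyloxy)carbonyl]oxy}-3,7,7-trimethyl-9-oxonon-2-enoate | O=CCC(C)(C)[C@@H](OC(=O)OCc1ccccc1)CC/C(C)=C\C(=O)OC | intermediate
13 | (E)-1-bromoprop-1-ene | C/C=C/Br | starting material
14 | methyl (2Z,6S,10E)-6-{[(benzyloxy)carbonyl]oxy}-9-hydroxy-3,7,7-trimethyldodeca-2,10-dienoate (both C9 epimers) | C/C=C/C(O)CC(C)(C)[C@@H](OC(=O)OCc1ccccc1)CC/C(C)=C\C(=O)OC | intermediate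
15 | methyl (2Z,6S,10E)-6-{[(benzyloxy)carbonyl]oxy}-3,7,7-trimethyl-9-oxododeca-2,10-dienoate | C/C=C/C(=O)CC(C)(C)[C@@H](OC(=O)OCc1ccccc1)CC/C(C)=C\C(=O)OC | intermediate
16 | methyl (2Z,6S,8Z,10E)-6-{[(benzyloxy)carbonyl]oxy}-9-[(tert-butyldimethylsilyl)oxy]-3,7,7-trimethyldodeca-2,8,10-trienoate | C/C=C/C(O[Si](C)(C)C(C)(C)C)=C/C(C)(C)[C@@H](OC(=O)OCc1ccccc1)CC/C(C)=C\C(=O)OC | intermediate (key-step precursor)
17 | methyl 3β-(benzyloxycarbonyloxy)-6-(tert-butyldimethylsilyloxy)drim-6-en-11-oate (5α-H; 8β-CH3; 9β-H; 10β-CH3) | COC(=O)[C@@H]1[C@@H](C)C=C(O[Si](C)(C)C(C)(C)C)[C@H]2C(C)(C)[C@@H](OC(=O)OCc3ccccc3)CC[C@]12C | intermediate (key-step product)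
18 | methyl 6-(tert-butyldimethylsilyloxy)-3β-hydroxydrim-6-en-11-oate | COC(=O)[C@@H]1[C@@H](C)C=C(O[Si](C)(C)C(C)(C)C)[C@H]2C(C)(C)[C@@H](O)CC[C@]12C | intermediate
19 | methyl 6-(tert-butyldimethylsilyloxy)-3-oxodrim-6-en-11-oate | COC(=O)[C@@H]1[C@@H](C)C=C(O[Si](C)(C)C(C)(C)C)[C@H]2C(C)(C)C(=O)CC[C@]12C | intermediate
20 | methyl 6-(tert-butyldimethylsilyloxy)-3α-hydroxydrim-6-en-11-oate | COC(=O)[C@@H]1[C@@H](C)C=C(O[Si](C)(C)C(C)(C)C)[C@H]2C(C)(C)[C@H](O)CC[C@]12C | intermediate (not isolated)
21 | 6-(tert-butyldimethylsilyloxy)drim-6-ene-3α,11-diol | OC[C@@H]1[C@@H](C)C=C(O[Si](C)(C)C(C)(C)C)[C@H]2C(C)(C)[C@H](O)CC[C@]12C | intermediate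
22 | isofraxidin (7-hydroxy-6,8-dimethoxy-2H-chromen-2-one) | COc1cc2ccc(=O)oc2c(OC)c1O | starting material
23 | 7-{[6-(tert-butyldimethylsilyloxy)-3α-hydroxydrim-6-en-11-yl]oxy}-6,8-dimethoxy-2H-chromen-2-one | COc1cc2ccc(=O)oc2c(OC)c1OC[C@@H]1[C@@H](C)C=C(O[Si](C)(C)C(C)(C)C)[C@H]2C(C)(C)[C@H](O)CC[C@]12C | intermediate
24 | isovaleryl chloride (3-methylbutanoyl chloride) | CC(C)CC(=O)Cl | starting material
25 | 11-[(6,8-dimethoxy-2-oxo-2H-chromen-7-yl)oxy]-6-(tert-butyldimethylsilyloxy)drim-6-en-3α-yl 3-methylbutanoate | COc1cc2ccc(=O)oc2c(OC)c1OC[C@@H]1[C@@H](C)C=C(O[Si](C)(C)C(C)(C)C)[C@H]2C(C)(C)[C@H](OC(=O)CC(C)C)CC[C@]12C | intermediate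
26 | 11-[(6,8-dimethoxy-2-oxo-2H-chromen-7-yl)oxy]-6-oxodrim-7-en-3α-yl 3-methylbutanoate (CNP0279705.1) | COc1cc2ccc(=O)oc2c(OC)c1OC[C@@H]1C(C)=CC(=O)[C@H]2C(C)(C)[C@H](OC(=O)CC(C)C)CC[C@]12C | target

**Step count and risks**

Total step count: 17. Longest linear sequence: 17 steps (1 → 26); compounds 6, 13, 22 and 24 are bought.

Steps most likely to fail:

1. Step 11 (cycloaddition). The single equatorial substituent at C3 may discriminate the two π-faces of the enoate only weakly, closure may partly give the cis-fused ring system, and long heating may erode the enol silane. The fallback sets out from enone 15 and closes the two rings ionically instead of thermally. Deprotonation at C5 with LiN(SiMe3)2 (THF, −78 → 0 °C) gives the cross-conjugated lithium dienolate, which can add to the enoate at C10 and then, through the resulting ester enolate, to C8 (intramolecular double Michael addition). Protonation should give methyl 3β-(benzyloxycarbonyloxy)-6-oxodriman-11-oate F1, whose C5 centre can equilibrate to the trans ring fusion. Silylation toward C7 (TBSOTf, Et3N; the C5 hydrogen lies between two quaternary carbons) returns to 17. Because C9 is then set stepwise and not by olefin geometry, its configuration would have to be confirmed before going on.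

2. Step 15 (etherification). Displacement at the β-branched C11 by a phenol flanked by two methoxy groups may be slow, so that the alkoxyphosphonium intermediate is diverted to alkylation of the reduced azodicarboxylate or to elimination. The fallback sets out from diol 21: selective sulfonylation of the primary alcohol (Tf2O, 2,6-lutidine, CH2Cl2, −78 °C) gives 6-(tert-butyldimethylsilyloxy)-3α-hydroxydrim-6-en-11-yl trifluoromethanesulfonate F2, which is displaced by the caesium salt of 22 (Cs2CO3, MeCN, 0 °C → rt) to return to 23.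

3. Step 17 (enone formation). Silicon-to-palladium transfer at the hindered tert-butyldimethylsilyl enol ether may be slow, leading to incomplete conversion or plain hydrolysis. The fallback sets out from 25: buffered fluoride (HF·pyridine, pyridine, THF, 0 °C) gives 11-[(6,8-dimethoxy-2-oxo-2H-chromen-7-yl)oxy]-6-oxodriman-3α-yl 3-methylbutanoate F3, and dehydrogenation with 2-iodoxybenzoic acid (DMSO, 70 °C) can only run toward C7–C8, since both carbons flanking C5 (C4 and C10) are quaternary; this returns to 26.

**Further compounds**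

F1 | step 11 | methyl 3β-(benzyloxycarbonyloxy)-6-oxodriman-11-oate (5α-H; 8β-CH3; 9β-H; 10β-CH3) | COC(=O)[C@@H]1[C@@H](C)CC(=O)[C@H]2C(C)(C)[C@@H](OC(=O)OCc3ccccc3)CC[C@]12C
F2 | step 15 | 6-(tert-butyldimethylsilyloxy)-3α-hydroxydrim-6-en-11-yl trifluoromethanesulfonate | O=S(=O)(OC[C@@H]1[C@@H](C)C=C(O[Si](C)(C)C(C)(C)C)[C@H]2C(C)(C)[C@H](O)CC[C@]12C)C(F)(F)F
F3 | step 17 | 11-[(6,8-dimethoxy-2-oxo-2H-chromen-7-yl)oxy]-6-oxodriman-3α-yl 3-methylbutanoate (8β-CH3) | COc1cc2ccc(=O)oc2c(OC)c1OC[C@@H]1[C@@H](C)CC(=O)[C@H]2C(C)(C)[C@H](OC(=O)CC(C)C)CC[C@]12C
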